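**Retrosynthetic overview**

1. Target ⇐ aldehyde-selective reduction and removal of two phenolic acetates from the all-trans 2-aryl-3-formyl-4-aroyl-oxolane; no ring bond is made here.
2. C4–C(=O)Ar bond ⇐ aroyl-radical conjugate addition (from O-acetylsyringic acid) to a 2-aryl-2,5-dihydrofuran-3-carbaldehyde; C3 and C4 then settle trans,trans relative to C2.
3. Oxolane ring (the only ring, formed first) ⇐ key C2–O1 bond: catalytic enantioselective oxa-Michael addition of glycolaldehyde to O-acetylconiferaldehyde, closed in the same flask by C3–C4 aldol condensation.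
4. Starting materials: 4-acetoxy-3-methoxycinnamaldehyde, glycolaldehyde dimer, syringic acid.

Note: the oxolane is numbered O1, C2 (guaiacyl carbon), C3, C4 (aroyl carbon), C5; in this numbering the target is (2S,3R,4S), 2,3-trans and 3,4-trans. 4-Acetoxy-3-methoxycinnamaldehyde is taken as a purchased stock chemical.

**Route**

Step 1
Reactants: 1 (E)-4-acetoxy-3-methoxycinnamaldehyde; 2 1,4-dioxane-2,5-diol (glycolaldehyde dimer)
Product: 4 4-[(2R)-3-formyl-2,5-dihydrofuran-2-yl]-2-methoxyphenyl acetate, via aldol adduct 3 (not isolated)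
Conditions: 2 (0.75 equiv), (S)-2-[diphenyl(trimethylsilyloxy)methyl]pyrrolidine (20 mol%), 2-nitrobenzoic acid (20 mol%), toluene, rt, 24–48 h
Reagents that add atoms: none
Why: Proposed new method: the amine and 1 form an iminium ion whose Re face at the β-carbon is shielded by the diphenyl(silyloxy)methyl group, so glycolaldehyde (freed from 2) adds through its hydroxyl oxygen from the Si face in a reversible oxa-Michael step that sets C2, the enamine so formed closes the ring by 5-exo aldol addition to the tethered formyl group (C3–C4), and E1cB loss of water makes the sequence irreversible and removes the two transient stereocentres; the closest known reactions are the amine-catalysed sulfa-Michael/aldol condensation of 1,4-dithiane-2,5-diol with enals and the oxa-Michael/aldol condensation of salicylaldehydes with enals to 2H-chromene-3-carbaldehydes (iminium–enamine organocascade).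

Step 2
Reactants: 5 syringic acid (4-hydroxy-3,5-dimethoxybenzoic acid)
Product: 6 4-acetoxy-3,5-dimethoxybenzoic acid
Conditions: Ac2O, pyridine, DMAP (cat.), 0 °C to rt; aq. HCl work-up
Reagents that add atoms: acetic anhydride, CC(=O)OC(C)=O
Why: Standard O-acetylation of the phenol (any mixed anhydride is hydrolysed on work-up), which keeps the electron-rich phenol from being oxidised in the photoredox step.

Step 3
Reactants: 4 4-[(2R)-3-formyl-2,5-dihydrofuran-2-yl]-2-methoxyphenyl acetate; 6 4-acetoxy-3,5-dimethoxybenzoic acid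
Product: 8 4-[(2S,3S,4S)-4-(4-acetoxy-3,5-dimethoxybenzoyl)-3-formyloxolan-2-yl]-2-methoxyphenyl acetate, via epimer mixture 7 (not isolated)
Conditions: Ir[dF(CF3)ppy]2(dtbbpy)PF6 (1 mol%), PPh3 (1.5 equiv), K2HPO4, CH2Cl2–H2O, blue LEDs, rt; then DBU (0.2 equiv), CH2Cl2, 0 °C
Reagents that add atoms: none
Why: Photoredox deoxygenative acyl-radical formation (the Ph3P radical cation captures the carboxylate of 6 and β-scission gives the aroyl radical and Ph3P=O) followed by Giese addition to the enal β-carbon C4, reduction and protonation; DBU then equilibrates the two enolisable centres C3 and C4 to the all-trans isomer dictated by the fixed C2 aryl group (C3 trans to C2, C4 trans to C3).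

Step 4
Reactants: 8 4-[(2S,3S,4S)-4-(4-acetoxy-3,5-dimethoxybenzoyl)-3-formyloxolan-2-yl]-2-methoxyphenyl acetate
Product: 10 (4-hydroxy-3,5-dimethoxyphenyl)[(3S,4R,5S)-5-(4-hydroxy-3-methoxyphenyl)-4-(hydroxymethyl)oxolan-3-yl]methanone, via hydroxy ketone diacetate 9 (not isolated)
Conditions: NaBH4 (0.3 equiv), MeOH–CH2Cl2, −78 °C; then K2CO3 (0.3 equiv), MeOH, 0 °C; aq. NH4Cl
Reagents that add atoms: none
Why: Chemoselective NaBH4 reduction of the aldehyde beside the hindered, electron-rich aryl ketone at −78 °C, then base-catalysed methanolysis (transesterification) of both aryl acetates; no stereocentre is formed and C4, the only enolisable one left, stays in its favoured trans position.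

**Compound list**

1 | (E)-4-acetoxy-3-methoxycinnamaldehyde | COc1cc(/C=C/C=O)ccc1OC(C)=O | starting material
2 | 1,4-dioxane-2,5-diol (glycolaldehyde dimer) | OC1COC(O)CO1 | starting material
3 | 4-[(2S)-3-formyl-4-hydroxyoxolan-2-yl]-2-methoxyphenyl acetate (aldol adduct, C3/C4 epimers) | COc1cc([C@H]2OCC(O)C2C=O)ccc1OC(C)=O | intermediate
4 | 4-[(2R)-3-formyl-2,5-dihydrofuran-2-yl]-2-methoxyphenyl acetate | COc1cc([C@H]2OCC=C2C=O)ccc1OC(C)=O | intermediate
5 | syringic acid | COc1cc(C(=O)O)cc(OC)c1O | starting material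
6 | 4-acetoxy-3,5-dimethoxybenzoic acid | COc1cc(C(=O)O)cc(OC)c1OC(C)=O | intermediate
7 | 4-[(2S)-4-(4-acetoxy-3,5-dimethoxybenzoyl)-3-formyloxolan-2-yl]-2-methoxyphenyl acetate (kinetic mixture of C3/C4 epimers) | COc1cc([C@H]2OCC(C(=O)c3cc(OC)c(OC(C)=O)c(OC)c3)C2C=O)ccc1OC(C)=O | intermediate
8 | 4-[(2S,3S,4S)-4-(4-acetoxy-3,5-dimethoxybenzoyl)-3-formyloxolan-2-yl]-2-methoxyphenyl acetate (all-trans) | COc1cc([C@H]2OC[C@@H](C(=O)c3cc(OC)c(OC(C)=O)c(OC)c3)[C@@H]2C=O)ccc1OC(C)=O | intermediate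
9 | 4-[(2S,3R,4S)-4-(4-acetoxy-3,5-dimethoxybenzoyl)-3-(hydroxymethyl)oxolan-2-yl]-2-methoxyphenyl acetate | COc1cc([C@H]2OC[C@@H](C(=O)c3cc(OC)c(OC(C)=O)c(OC)c3)[C@@H]2CO)ccc1OC(C)=O | intermediate
10 | (4-hydroxy-3,5-dimethoxyphenyl)[(3S,4R,5S)-5-(4-hydroxy-3-methoxyphenyl)-4-(hydroxymethyl)oxolan-3-yl]methanone (CNP0169680.1) | COc1cc([C@H]2OC[C@@H](C(=O)c3cc(OC)c(O)c(OC)c3)[C@@H]2CO)ccc1O | target

**Step count**

Total steps: 4. Longest linear sequence: 3 (steps 1, 3, 4).

**Steps most likely to fail**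

Step 1 (the proposed new cascade). Glycolaldehyde may react through its own enamine (C-alkylation, self-aldol), the oxa-Michael adduct may fail to close, or the ee may be low. The sense of induction is assumed from the usual Si-face model; the enantiomeric catalyst is equally available. The fallback uses known chemistry only, sets out from 1 and comes back at 4:
- Ozonolysis of 1 (O3, CH2Cl2–MeOH, −78 °C, then Me2S) gives 4-formyl-2-methoxyphenyl acetate F1.
- An asymmetric Morita–Baylis–Hillman reaction of F1 with 1,1,1,3,3,3-hexafluoropropan-2-yl acrylate (β-isocupreidine, DMF, −55 °C) gives 1,1,1,3,3,3-hexafluoropropan-2-yl (R)-2-[(4-acetoxy-3-methoxyphenyl)(hydroxy)methyl]prop-2-enoate F2.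
- O-Allylation (allyl bromide, Ag2O) gives 1,1,1,3,3,3-hexafluoropropan-2-yl (R)-2-[(4-acetoxy-3-methoxyphenyl)(prop-2-enyloxy)methyl]prop-2-enoate F3.
- Ring-closing metathesis (second-generation Grubbs catalyst, CH2Cl2, 40 °C) gives 1,1,1,3,3,3-hexafluoropropan-2-yl (2R)-2-(4-acetoxy-3-methoxyphenyl)-2,5-dihydrofuran-3-carboxylate F4.
- iBu2AlH (excess, CH2Cl2, −78 °C) reduces the ester and the acetate to 4-[(2R)-3-(hydroxymethyl)-2,5-dihydrofuran-2-yl]-2-methoxyphenol F5.
- MnO2 gives (2R)-2-(4-hydroxy-3-methoxyphenyl)-2,5-dihydrofuran-3-carbaldehyde F6, and Ac2O/pyridine then returns 4.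

Step 3 (aroyl-radical addition and equilibration). The trisubstituted cyclic enal is a slow radical acceptor, and DBU could open the ring by β-elimination from the C3 enolate. The fallback inverts the polarity at C4, sets out from 4 and comes back at 10:
- An N-heterocyclic carbene (IMes·HCl, DBU, THF) converts 4 into its homoenolate, whose C4 adds to commercial 4-acetoxy-3,5-dimethoxybenzaldehyde. Lactonisation gives the cis-fused lactone (3aR,6S,6aS)-6-(4-acetoxy-3-methoxyphenyl)-3-(4-acetoxy-3,5-dimethoxyphenyl)tetrahydro-1H,3H-furo[3,4-c]furan-1-one F7, with both new bonds anti to the C2 aryl group.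
- LiAlH4 opens the lactone and removes both acetates to give 4-[(2S,3R,4R)-4-[hydroxy(4-hydroxy-3,5-dimethoxyphenyl)methyl]-3-(hydroxymethyl)oxolan-2-yl]-2-methoxyphenol F8.
- DDQ (1 equiv, 0 °C) oxidises only the p-hydroxybenzylic carbinol to the 3,4-cis ketone (4-hydroxy-3,5-dimethoxyphenyl)[(3R,4R,5S)-5-(4-hydroxy-3-methoxyphenyl)-4-(hydroxymethyl)oxolan-3-yl]methanone F9.
- K2CO3/MeOH epimerises F9 at the carbon α to the ketone to give 10.

Step 4 (aldehyde-selective reduction). The ketone may be partly reduced, or base may open the β-alkoxy ketone. The fallback gives up the chemoselectivity, sets out from 8 and comes back at 9: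
- Excess NaBH4 (EtOH–THF, 0 °C) reduces both carbonyl groups to 4-[(2S,3R,4S)-4-[(4-acetoxy-3,5-dimethoxyphenyl)(hydroxy)methyl]-3-(hydroxymethyl)oxolan-2-yl]-2-methoxyphenyl acetate F10.
- Activated MnO2 (CH2Cl2, rt) re-oxidises only the benzylic alcohol to give 9, which is deacetylated as in step 4.

**Further compounds**

F1 | step 1 | 4-formyl-2-methoxyphenyl acetate | COc1cc(C=O)ccc1OC(C)=O
F2 | step 1 | 1,1,1,3,3,3-hexafluoropropan-2-yl (R)-2-[(4-acetoxy-3-methoxyphenyl)(hydroxy)methyl]prop-2-enoate | COc1cc([C@@H](O)C(=C)C(=O)OC(C(F)(F)F)C(F)(F)F)ccc1OC(C)=O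
F3 | step 1 | 1,1,1,3,3,3-hexafluoropropan-2-yl (R)-2-[(4-acetoxy-3-methoxyphenyl)(prop-2-enyloxy)methyl]prop-2-enoate | COc1cc([C@@H](OCC=C)C(=C)C(=O)OC(C(F)(F)F)C(F)(F)F)ccc1OC(C)=O
F4 | step 1 | 1,1,1,3,3,3-hexafluoropropan-2-yl (2R)-2-(4-acetoxy-3-methoxyphenyl)-2,5-dihydrofuran-3-carboxylate | COc1cc([C@H]2OCC=C2C(=O)OC(C(F)(F)F)C(F)(F)F)ccc1OC(C)=O
F5 | step 1 | 4-[(2R)-3-(hydroxymethyl)-2,5-dihydrofuran-2-yl]-2-methoxyphenol | COc1cc([C@H]2OCC=C2CO)ccc1O
F6 | step 1 | (2R)-2-(4-hydroxy-3-methoxyphenyl)-2,5-dihydrofuran-3-carbaldehyde | COc1cc([C@H]2OCC=C2C=O)ccc1O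
F7 | step 3 | (3aR,6S,6aS)-6-(4-acetoxy-3-methoxyphenyl)-3-(4-acetoxy-3,5-dimethoxyphenyl)tetrahydro-1H,3H-furo[3,4-c]furan-1-one (epimers at C3) | COc1cc([C@H]2OC[C@@H]3C(c4cc(OC)c(OC(C)=O)c(OC)c4)OC(=O)[C@H]23)ccc1OC(C)=O
F8 | step 3 | 4-[(2S,3R,4R)-4-[hydroxy(4-hydroxy-3,5-dimethoxyphenyl)methyl]-3-(hydroxymethyl)oxolan-2-yl]-2-methoxyphenol (carbinol epimers) | COc1cc([C@H]2OC[C@H](C(O)c3cc(OC)c(O)c(OC)c3)[C@@H]2CO)ccc1O
F9 | step 3 | (4-hydroxy-3,5-dimethoxyphenyl)[(3R,4R,5S)-5-(4-hydroxy-3-methoxyphenyl)-4-(hydroxymethyl)oxolan-3-yl]methanone | COc1cc([C@H]2OC[C@H](C(=O)c3cc(OC)c(O)c(OC)c3)[C@@H]2CO)ccc1O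
F10 | step 4 | 4-[(2S,3R,4S)-4-[(4-acetoxy-3,5-dimethoxyphenyl)(hydroxy)methyl]-3-(hydroxymethyl)oxolan-2-yl]-2-methoxyphenyl acetate (carbinol epimers) | COc1cc([C@H]2OC[C@@H](C(O)c3cc(OC)c(OC(C)=O)c(OC)c3)[C@@H]2CO)ccc1OC(C)=O
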